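## The problem

The target has a single carbocycle, a cyclohex-2-enone, with an oxirane fused onto its C5–C6 bond. Every ring carbon is substituted: C1 ketone, C2 (E)-hept-1-enyl, C3 hydroxymethyl, C4 secondary carbinol, C5 epoxide CH, and C6 a fully substituted epoxide carbon carrying the (E)-2-methylbut-2-enoic acid chain. Ring construction is therefore not the difficulty; the difficulty is to place six different substituents and three contiguous stereocentres (C4, C5, C6) in absolute terms. The C4 oxygen and the epoxide oxygen are cis, and C5 and C6 are tied together by the oxirane, so fixing O4 and O5 together and then bridging O5 stereospecifically to C6 controls all three centres, with C4/C5 governing C6. Late intermediates are fragile. The α,β-epoxy ketone and the cross-conjugated dienone do not tolerate base, because the chain CH2 on C6 is vinylogously acidic and its deprotonation opens the oxirane, and deprotonation at C4 leads towards aromatisation; the heptenyl diene does not survive peracid, iodine or metathesis catalysts. The enabling feature is the cis arrangement of the oxygens on the adjacent carbons C4 and C5. This is the pattern of an arene cis-dihydrodiol, so a dioxygenase can deliver both oxygens to a para-dihalobenzene whose halogens mark C3 and C6, and O5 then only has to move from a C6–C1 epoxide into the C5–C6 position. Throughout, ring atoms carry the locants of the target; α is the ring face of the C4 oxygen and β the opposite face.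

## Retrosynthesis

**20 from 19.** The last disconnection removes only protecting-group bonds: the O–Si bonds at O4 and at the primary oxygen, and the O–C bond of a tert-butyl ester. A methyl ester would need hydroxide on the base-labile epoxy dienone, whereas this acid-labile set allows one protic step. Compound 19 is no simpler in skeleton, but it is the form in which the polar groups can pass through the palladium steps. The forward step must cleave a secondary silyl ether without opening the oxirane.

**19 from 16 and 18; 18 from 17.** The sp2–sp2 bond between C2 and the heptenyl chain is cut to give α-iodoenone 16 and alkenylstannane 18, which comes from hept-1-yne 17 by C–Sn bond formation. Cutting here, and not carrying the diene from an earlier stage, keeps the peracid, metathesis and iodination steps away from a conjugated diene; an aldol or olefination at C2 would need base. Compound 16 lacks seven carbons and the diene. The coupling must join a fully substituted alkene carbon under neutral conditions with retention of the E geometry.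

**16 from 15; 15 from 13 and 14.** The C2–I bond is removed, then the chain C=C bond is cut by a cross-metathesis transform into the allyl group of 13 and tert-butyl methacrylate 14. Metathesis is preferred to a Wittig reaction because the aldehyde needed for the latter would sit β to the oxirane and eliminate. It precedes iodination because iodine would add to a terminal alkene. Compound 13 is simpler by four carbons and one stereodefined alkene. The forward steps must give the E trisubstituted enoate and iodinate a β,β-disubstituted enone at its only α-CH.

**13 from 12, 11 and 10.** These are functional-group changes only: the C1 ketone goes back to the carbinol of 12, the primary silyl ether to diol 11, and the hydroxymethyl group to the methyl ester of 10. The ester is kept up to this point because it deactivates C2=C3 towards the peracid and tames the vinyl epoxide; it is reduced only after the oxirane has left the allylic position. The forward steps need hydride reduction of an enoate beside an oxirane, discrimination of a primary from a hindered secondary hydroxyl, and oxidation of the single free hydroxyl.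

**10 from 9.** This is the strategic disconnection. The O5–C6 bond of the oxirane is cut and the O1–C6 bond re-formed, which moves the epoxide back from C5–C6 to C6–C1 and turns the C1 carbinol into an epoxide carbon. Epoxidising a C5=C6 enone instead would need a separate source of chirality and facial control relative to C4; this cut lets O5 be an enzymatic oxygen and creates C6 by inversion. Compound 9 has the same atoms, but its stereocentres trace back to one arene oxidation and one substrate-controlled epoxidation. The forward reaction needs O5 free and anti to the C6–C1 oxirane, O4 blocked, and an equilibrium lying on the side of 10.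

**9 from 8, 7 and 6.** The O4–Si bond is removed to give epoxy diol 8, both hydroxyls are re-masked as the triethylsilyl ethers of 7, and the two C–O bonds of the C6–C1 oxirane are cut to give triene ester 6. Silyl ethers are chosen over an acetonide because buffered fluoride removes them beside a vinyl epoxide, where aqueous acid would not be safe. Peracid epoxidation is chosen over halohydrin closure because the latter puts the epoxide syn to the ring oxygens. The peracid must pick the C1=C6 alkene out of three and the face anti to the silyloxy groups; the monosilylation must pick O4.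

**6 from 4 and 5; 4 from 3.** The C6–allyl bond is cut to vinyl bromide 4 and allyltributylstannane 5, then the C3–CO2Me bond is cut to iodide 3. Halogen reactivity dictates the order: the iodide reacts first, so iodine must mark C3 and bromine C6. The precursors are simpler by both carbon substituents. The forward steps need complete iodide-over-bromide selectivity, and a coupling next to a silyloxy-bearing carbon that does not isomerise the skipped triene.

**3 from 2 and 1.** The O–Si bonds are removed and the C4–O and C5–O bonds are disconnected to 1-bromo-4-iodobenzene 1. No chemical reagent cis-dihydroxylates a benzene ring; the enzyme does so and sets both carbinol centres at once. The precursor is an achiral commodity arene. The forward step requires iodine to take the directing role in the active site.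

## Roads not taken

Alternative 1: The ring would be cut at C3–C4 and C1–C2 and assembled from a prochiral 3,3-disubstituted cyclobutanone and a 1,3-enyne. Zerovalent nickel (Ni(cod)2 with a chiral phosphine) would couple carbonyl and alkyne, open the four-membered ring by β-carbon elimination and close cyclohexenone A1.
- Merits: one catalytic step forms the whole carbocycle with the heptenyl and silyloxymethyl groups already on C2 and C3, so no late halogenation or Stille coupling is needed. In convergency and C–C bond economy it is better than the chosen plan.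
- Weak points: A1 has its carbonyl at C4 and methylenes at C1 and C5. The target would then need oxidation at C1 beside a diene, closure of the oxirane from the tertiary oxygen after functionalising C5, and a face-selective reduction at C4. Enantiotopic C–C bond selection on a cyclobutanone whose two substituents differ little in size, together with the regiochemistry of enyne insertion, is unproven for this substitution.
- Comparison: the chosen plan sets against the better convergency a stereotriad that comes from one enzymatic oxidation and a stereospecific relay, and an oxidation pattern that is correct from the start.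

Alternative 2: The C2=C3 bond would be cut and the ring closed by enyne metathesis of an acyclic epoxy enyne. The second-generation Grubbs catalyst under ethylene would join the terminal alkyne to the 1,1-disubstituted alkene and give dienol epoxide A2, with a vinyl group on C2.
- Merits: the ring closure is irreversible, which the epoxide migration of the chosen plan is not. The vinyl group could be extended to the heptenyl chain by cross-metathesis, avoiding iodination and tin. In these respects it is the stronger route.
- Weak points: A2 requires an open-chain precursor with four contiguous stereocentres, among them a fully substituted epoxide carbon carrying both the enoate chain and a propargylic carbinol, each set by its own asymmetric step. The hindered 1,1-disubstituted alkene, competing closure modes and E-selective extension of a 1,3-diene add uncertainty.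
- Comparison: the chosen plan sets against the safer ring closure a much shorter stereochemical set-up from an achiral arene.

Alternative 3: The ring would be cut at C4–C5, C6–C1 and C1–C2 and made by benzannulation of a dienyl(methoxy)carbene complex of Cr(CO)5 with a terminal alkyne and one CO ligand, giving 4-methoxyphenol A3.
- Merits: it is the most convergent option, places all three side chains regioselectively in one step, and passes through a robust aromatic intermediate.
- Weak points: A3 is flat, so all three stereocentres must be created afterwards at the quinone level. This needs oxidation beside an electron-rich diene, epoxidation of C5=C6 that is both regio- and enantioselective without a substrate handle, and reduction of the C4 carbonyl in preference to C1 and syn to the oxirane. Chromium is used stoichiometrically.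
- Comparison: the chosen plan is longer in C–C bond construction, but its stereocontrol is substrate-based throughout and needs no enantioselective quinone epoxidation.

Key step: step 8

Assumption: toluene dioxygenase is taken to place iodine, the larger halogen, in the directing position, which fixes diol 2 as (1S,2R); its enantiomeric purity is treated as a risk of step 1.

## Steps

Step 1
Reactants: 1 1-bromo-4-iodobenzene
Product: 2 (1S,2R)-3-bromo-6-iodocyclohexa-3,5-diene-1,2-diol (cis-diol; target locants: C3–I, C6–Br, 4α,5α-diol)
Conditions: whole cells of E. coli JM109(pDTG601) expressing toluene dioxygenase, air, glucose, phosphate buffer pH 7, 30 °C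
Reagents that add atoms: dioxygen O=O
Why: Enzymatic arene cis-dihydroxylation; both oxygens are delivered to one face of the C4–C5 bond, and the larger halogen is expected to direct as it does with para-disubstituted benzenes, which sets C4 and C5 together.

Step 2
Reactants: 2 (1S,2R)-3-bromo-6-iodocyclohexa-3,5-diene-1,2-diol
Product: 3 bis(triethylsilyl) ether of 2 (C3–I, C6–Br, 4α,5α-bis(triethylsilyloxy) diene)
Conditions: Et3SiOTf (2.5 equiv), 2,6-lutidine, CH2Cl2, −78 to 0 °C
Reagents that add atoms: triethylsilyl trifluoromethanesulfonate CC[Si](CC)(CC)OS(=O)(=O)C(F)(F)F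
Why: Silyl ether formation under basic conditions avoids the acid-promoted dehydration of the dihydrodiol to a phenol; the two silyloxy groups later shield the α face and are removable with buffered fluoride.

Step 3
Reactants: 3 bis(triethylsilyl) ether of 2
Product: 4 methyl (5R,6R)-4-bromo-5,6-bis(triethylsilyloxy)cyclohexa-1,3-diene-1-carboxylate (target locants: C3–CO2Me, C6–Br)
Conditions: PdCl2(PPh3)2 (3 mol %), CO (1 atm), MeOH, Et3N, DMF, 45 °C
Reagents that add atoms: carbon monoxide [C-]#[O+]; methanol CO
Why: Palladium-catalysed alkoxycarbonylation; zerovalent palladium formed in situ inserts into the C–I bond far faster than into the C–Br bond, so only C3 is carbonylated at this temperature.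

Step 4
Reactants: 4 methyl (5R,6R)-4-bromo-5,6-bis(triethylsilyloxy)cyclohexa-1,3-diene-1-carboxylate; 5 allyltributylstannane
Product: 6 methyl (5S,6R)-4-allyl-5,6-bis(triethylsilyloxy)cyclohexa-1,3-diene-1-carboxylate (target locants: C3–CO2Me, C6–allyl)
Conditions: Pd2(dba)3 (2.5 mol %), AsPh3 (10 mol %), NMP, 50 °C
Reagents that add atoms: none
Why: Stille coupling; the bromide is activated as the δ-position of a dienoate, and the mild arsine conditions should keep the skipped triene from isomerising into conjugation.

Step 5
Reactants: 6 methyl (5S,6R)-4-allyl-5,6-bis(triethylsilyloxy)cyclohexa-1,3-diene-1-carboxylate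
Product: 7 methyl 6α-allyl-1β,6β-epoxy-4α,5α-bis(triethylsilyloxy)cyclohex-2-ene-3-carboxylate
Conditions: mCPBA (1.1 equiv), NaHCO3, CH2Cl2, 0 °C
Reagents that add atoms: 3-chloroperoxybenzoic acid OOC(=O)c1cccc(Cl)c1
Why: Prilezhaev epoxidation; the trisubstituted C1=C6 alkene should react ahead of the ester-deactivated C2=C3 and the monosubstituted allyl alkene, and the two α silyloxy groups send the peracid to the β face, placing the oxirane anti to O5.

Step 6
Reactants: 7 methyl 6α-allyl-1β,6β-epoxy-4α,5α-bis(triethylsilyloxy)cyclohex-2-ene-3-carboxylate
Product: 8 methyl 6α-allyl-1β,6β-epoxy-4α,5α-dihydroxycyclohex-2-ene-3-carboxylate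
Conditions: Bu4NF/AcOH (1:1), THF, 0 °C to rt
Reagents that add atoms: none
Why: Fluoride-mediated cleavage of triethylsilyl ethers; the acetic acid buffer keeps free alkoxide from forming, so the epoxide does not migrate prematurely, and the ester-deactivated vinyl epoxide is not exposed to acid.

Step 7
Reactants: 8 methyl 6α-allyl-1β,6β-epoxy-4α,5α-dihydroxycyclohex-2-ene-3-carboxylate
Product: 9 methyl (1R,4R,5R,6S)-4-(tert-butyldimethylsilyloxy)-5-hydroxy-6-(prop-2-en-1-yl)-7-oxabicyclo[4.1.0]hept-2-ene-3-carboxylate (target locants: 4α-silyloxy, 5α-hydroxy, 1β,6β-epoxide, 6α-allyl)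
Conditions: t-BuMe2SiOTf (1.05 equiv), 2,6-lutidine, CH2Cl2, −78 °C
Reagents that add atoms: tert-butyldimethylsilyl trifluoromethanesulfonate CC(C)(C)[Si](C)(C)OS(=O)(=O)C(F)(F)F
Why: Sterically controlled monosilylation of a cis-diol; O5 is flanked by the fully substituted C6 with its cis allyl group, so the bulky silyl triflate should take O4, and any O5 silyl isomer would be expected to return by cis-vicinal silyl shift under the base of step 8.

Step 8
Reactants: 9 methyl (1R,4R,5R,6S)-4-(tert-butyldimethylsilyloxy)-5-hydroxy-6-(prop-2-en-1-yl)-7-oxabicyclo[4.1.0]hept-2-ene-3-carboxylate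
Product: 10 methyl (1R,2R,5R,6S)-2-(tert-butyldimethylsilyloxy)-5-hydroxy-6-(prop-2-en-1-yl)-7-oxabicyclo[4.1.0]hept-3-ene-3-carboxylate (target locants: 4α-silyloxy, 5α,6α-epoxide, 6β-allyl, 1β-hydroxy)
Conditions: t-BuOK (0.2 equiv), THF/t-BuOH, 0 °C to rt; pH 7 buffer
Reagents that add atoms: none
Why: The base reversibly forms the O5 alkoxide, which attacks C6 on the α face, anti to the C6–O bond of the β oxirane, so that the C5–O–C6 epoxide forms as the old one opens to the C1 alkoxide, which t-BuOH protonates. The closest known reaction type is the Payne rearrangement of 2,3-epoxy alcohols, established for cyclohexane epoxy alcohols and for attack at a fully substituted epoxide carbon. The new oxirane closes in the 3-exo-tet mode. The one new stereocentre, C6, arises by inversion and is therefore dictated by the configuration of C5 from step 1 and by the anti epoxide from step 5, while C5 and C1 keep their oxygens with retention. The step needs O5 as the only nucleophile and an anti epoxy alcohol; the silyl ether on O4 and the facial outcome of step 5 secure both. The equilibrium is expected to favour 10 because the α-face crowding of C4-silyloxy, C5-hydroxyl and C6-allyl is relieved and the oxirane leaves the allylic position. Catalytic base and low temperature should limit isomerisation of the γ-hydroxy enoate, and recovered 9 can be resubmitted.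

Step 9
Reactants: 10 methyl (1R,2R,5R,6S)-2-(tert-butyldimethylsilyloxy)-5-hydroxy-6-(prop-2-en-1-yl)-7-oxabicyclo[4.1.0]hept-3-ene-3-carboxylate
Product: 11 6β-allyl-4α-(tert-butyldimethylsilyloxy)-5α,6α-epoxy-3-(hydroxymethyl)cyclohex-2-en-1β-ol
Conditions: i-Bu2AlH (4 equiv), CH2Cl2, −78 °C; aq. potassium sodium tartrate
Reagents that add atoms: none
Why: 1,2-Reduction of a conjugated ester by an aluminium hydride; at −78 °C the non-allylic oxirane and the silyl ether should be untouched, and the aluminium alkoxide at O1 is not nucleophilic enough to reverse step 8.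

Step 10
Reactants: 11 6β-allyl-4α-(tert-butyldimethylsilyloxy)-5α,6α-epoxy-3-(hydroxymethyl)cyclohex-2-en-1β-ol
Product: 12 6β-allyl-4α-(tert-butyldimethylsilyloxy)-3-[(tert-butyldimethylsilyloxy)methyl]-5α,6α-epoxycyclohex-2-en-1β-ol
Conditions: t-BuMe2SiCl (1.1 equiv), imidazole, CH2Cl2, 0 °C
Reagents that add atoms: tert-butyldimethylsilyl chloride CC(C)(C)[Si](C)(C)Cl
Why: Selective silylation of a primary allylic alcohol in the presence of a secondary one that adjoins the fully substituted C6; imidazole is too weak a base to set the epoxide migrating.

Step 11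
Reactants: 12 6β-allyl-4α-(tert-butyldimethylsilyloxy)-3-[(tert-butyldimethylsilyloxy)methyl]-5α,6α-epoxycyclohex-2-en-1β-ol
Product: 13 6β-allyl-4α-(tert-butyldimethylsilyloxy)-3-[(tert-butyldimethylsilyloxy)methyl]-5α,6α-epoxycyclohex-2-en-1-one
Conditions: Dess–Martin periodinane, NaHCO3, CH2Cl2, 0 °C to rt
Reagents that add atoms: none
Why: Dess–Martin oxidation of the only free hydroxyl under buffered, non-basic conditions; it removes the C1 stereocentre and makes any return of the epoxide impossible.

Step 12
Reactants: 13 6β-allyl-4α-(tert-butyldimethylsilyloxy)-3-[(tert-butyldimethylsilyloxy)methyl]-5α,6α-epoxycyclohex-2-en-1-one; 14 tert-butyl methacrylate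
Product: 15 tert-butyl (E)-4-[4α-(tert-butyldimethylsilyloxy)-3-[(tert-butyldimethylsilyloxy)methyl]-5α,6α-epoxy-1-oxocyclohex-2-en-6β-yl]-2-methylbut-2-enoate
Conditions: second-generation Grubbs catalyst (H2IMes)(PCy3)Cl2Ru=CHPh (5 mol %), 14 (10 equiv), CH2Cl2, 40 °C
Reagents that add atoms: none
Why: Olefin cross-metathesis of a terminal alkene with a methacrylate ester, which gives the trisubstituted enoate with the E geometry under thermodynamic control; the trisubstituted ring alkene does not take part.

Step 13
Reactants: 15 tert-butyl (E)-4-[4α-(tert-butyldimethylsilyloxy)-3-[(tert-butyldimethylsilyloxy)methyl]-5α,6α-epoxy-1-oxocyclohex-2-en-6β-yl]-2-methylbut-2-enoate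
Product: 16 tert-butyl (E)-4-[4α-(tert-butyldimethylsilyloxy)-3-[(tert-butyldimethylsilyloxy)methyl]-5α,6α-epoxy-2-iodo-1-oxocyclohex-2-en-6β-yl]-2-methylbut-2-enoate
Conditions: I2, PhI(OCOCF3)2, pyridine, CH2Cl2, rt, dark
Reagents that add atoms: iodine II
Why: α-Iodination of an enone with an electrophilic iodine–pyridine system, a combination suited to β-substituted cyclohexenones; C2 is the only α-CH and the electron-poor enoate alkene of the chain does not react.

Step 14
Reactants: 17 hept-1-yne
Product: 18 (E)-tributyl(hept-1-en-1-yl)stannane
Conditions: Bu3SnH (1.1 equiv), AIBN (cat.), neat, 90 °C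
Reagents that add atoms: tributyltin hydride CCCC[SnH](CCCC)CCCC
Why: Radical hydrostannation of a terminal alkyne places tin on the terminal carbon, and reversible addition of tin radicals under these conditions should equilibrate the product to the E alkenylstannane.

Step 15
Reactants: 16 tert-butyl (E)-4-[4α-(tert-butyldimethylsilyloxy)-3-[(tert-butyldimethylsilyloxy)methyl]-5α,6α-epoxy-2-iodo-1-oxocyclohex-2-en-6β-yl]-2-methylbut-2-enoate; 18 (E)-tributyl(hept-1-en-1-yl)stannane
Product: 19 tert-butyl (E)-4-[4α-(tert-butyldimethylsilyloxy)-3-[(tert-butyldimethylsilyloxy)methyl]-5α,6α-epoxy-2-[(E)-hept-1-en-1-yl]-1-oxocyclohex-2-en-6β-yl]-2-methylbut-2-enoate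
Conditions: Pd2(dba)3 (5 mol %), AsPh3 (20 mol %), CuI (10 mol %), NMP, rt to 40 °C
Reagents that add atoms: none
Why: Stille coupling of an α-iodoenone with an alkenylstannane under neutral conditions; the alkene geometry of 18 is retained and the base-sensitive epoxy enone is not exposed to base.

Step 16
Reactants: 19 tert-butyl (E)-4-[4α-(tert-butyldimethylsilyloxy)-3-[(tert-butyldimethylsilyloxy)methyl]-5α,6α-epoxy-2-[(E)-hept-1-en-1-yl]-1-oxocyclohex-2-en-6β-yl]-2-methylbut-2-enoate
Product: 20 (2E)-4-[(1R,5R,6R)-3-[(1E)-hept-1-en-1-yl]-5-hydroxy-4-(hydroxymethyl)-2-oxo-7-oxabicyclo[4.1.0]hept-3-en-1-yl]-2-methylbut-2-enoic acid (the target)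
Conditions: CF3CO2H/CH2Cl2/H2O (10:10:1), 0 °C to rt
Reagents that add atoms: none
Why: Acidolysis of the tert-butyl ester with loss of isobutene and acid hydrolysis of both silyl ethers in one operation; the oxirane is deactivated towards acid by the adjacent ketone and by the oxygen on C4, and no base touches the final compound.

## Compound list

1 | 1-bromo-4-iodobenzene | Brc1ccc(I)cc1 | starting material
2 | (1S,2R)-3-bromo-6-iodocyclohexa-3,5-diene-1,2-diol | IC1=CC=C(Br)[C@H](O)[C@@H]1O | intermediate
3 | bis(triethylsilyl) ether of 2 | IC1=CC=C(Br)[C@H](O[Si](CC)(CC)CC)[C@@H]1O[Si](CC)(CC)CC | intermediate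
4 | methyl (5R,6R)-4-bromo-5,6-bis(triethylsilyloxy)cyclohexa-1,3-diene-1-carboxylate | COC(=O)C1=CC=C(Br)[C@H](O[Si](CC)(CC)CC)[C@@H]1O[Si](CC)(CC)CC | intermediate
5 | allyltributylstannane | C=CC[Sn](CCCC)(CCCC)CCCC | starting material
6 | methyl (5S,6R)-4-allyl-5,6-bis(triethylsilyloxy)cyclohexa-1,3-diene-1-carboxylate | COC(=O)C1=CC=C(CC=C)[C@H](O[Si](CC)(CC)CC)[C@@H]1O[Si](CC)(CC)CC | intermediate
7 | methyl 6α-allyl-1β,6β-epoxy-4α,5α-bis(triethylsilyloxy)cyclohex-2-ene-3-carboxylate | C1=C(C(=O)OC)[C@@H](O[Si](CC)(CC)CC)[C@@H](O[Si](CC)(CC)CC)[C@]2(CC=C)O[C@H]12 | intermediate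
8 | methyl 6α-allyl-1β,6β-epoxy-4α,5α-dihydroxycyclohex-2-ene-3-carboxylate | C1=C(C(=O)OC)[C@@H](O)[C@@H](O)[C@]2(CC=C)O[C@H]12 | intermediate
9 | methyl (1R,4R,5R,6S)-4-(tert-butyldimethylsilyloxy)-5-hydroxy-6-(prop-2-en-1-yl)-7-oxabicyclo[4.1.0]hept-2-ene-3-carboxylate | C1=C(C(=O)OC)[C@@H](O[Si](C)(C)C(C)(C)C)[C@@H](O)[C@]2(CC=C)O[C@H]12 | intermediate
10 | methyl (1R,2R,5R,6S)-2-(tert-butyldimethylsilyloxy)-5-hydroxy-6-(prop-2-en-1-yl)-7-oxabicyclo[4.1.0]hept-3-ene-3-carboxylate | C1=C(C(=O)OC)[C@@H](O[Si](C)(C)C(C)(C)C)[C@H]2O[C@@]2(CC=C)[C@@H]1O | intermediate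
11 | 6β-allyl-4α-(tert-butyldimethylsilyloxy)-5α,6α-epoxy-3-(hydroxymethyl)cyclohex-2-en-1β-ol | C1=C(CO)[C@@H](O[Si](C)(C)C(C)(C)C)[C@H]2O[C@@]2(CC=C)[C@@H]1O | intermediate
12 | 6β-allyl-4α-(tert-butyldimethylsilyloxy)-3-[(tert-butyldimethylsilyloxy)methyl]-5α,6α-epoxycyclohex-2-en-1β-ol | C1=C(CO[Si](C)(C)C(C)(C)C)[C@@H](O[Si](C)(C)C(C)(C)C)[C@H]2O[C@@]2(CC=C)[C@@H]1O | intermediate
13 | 6β-allyl-4α-(tert-butyldimethylsilyloxy)-3-[(tert-butyldimethylsilyloxy)methyl]-5α,6α-epoxycyclohex-2-en-1-one | C1=C(CO[Si](C)(C)C(C)(C)C)[C@@H](O[Si](C)(C)C(C)(C)C)[C@H]2O[C@@]2(CC=C)C1=O | intermediate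
14 | tert-butyl methacrylate | C=C(C)C(=O)OC(C)(C)C | starting material
15 | tert-butyl (E)-4-[4α-(tert-butyldimethylsilyloxy)-3-[(tert-butyldimethylsilyloxy)methyl]-5α,6α-epoxy-1-oxocyclohex-2-en-6β-yl]-2-methylbut-2-enoate | C1=C(CO[Si](C)(C)C(C)(C)C)[C@@H](O[Si](C)(C)C(C)(C)C)[C@H]2O[C@@]2(C/C=C(\C)C(=O)OC(C)(C)C)C1=O | intermediate
16 | 2-iodo derivative of 15 | IC1=C(CO[Si](C)(C)C(C)(C)C)[C@@H](O[Si](C)(C)C(C)(C)C)[C@H]2O[C@@]2(C/C=C(\C)C(=O)OC(C)(C)C)C1=O | intermediate
17 | hept-1-yne | CCCCCC#C | starting material
18 | (E)-tributyl(hept-1-en-1-yl)stannane | CCCCC/C=C/[Sn](CCCC)(CCCC)CCCC | intermediate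
19 | tert-butyl (E)-4-[4α-(tert-butyldimethylsilyloxy)-3-[(tert-butyldimethylsilyloxy)methyl]-5α,6α-epoxy-2-[(E)-hept-1-en-1-yl]-1-oxocyclohex-2-en-6β-yl]-2-methylbut-2-enoate | CCCCC/C=C/C1=C(CO[Si](C)(C)C(C)(C)C)[C@@H](O[Si](C)(C)C(C)(C)C)[C@H]2O[C@@]2(C/C=C(\C)C(=O)OC(C)(C)C)C1=O | intermediate
20 | (2E)-4-[(1R,5R,6R)-3-[(1E)-hept-1-en-1-yl]-5-hydroxy-4-(hydroxymethyl)-2-oxo-7-oxabicyclo[4.1.0]hept-3-en-1-yl]-2-methylbut-2-enoic acid | CCCCC/C=C/C1=C(CO)[C@@H](O)[C@H]2O[C@@]2(C/C=C(\C)C(=O)O)C1=O | target

Total step count: 16. Longest linear sequence: 15 steps (steps 1 to 13, then 15 and 16; step 14 is a side branch).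

## Least certain steps

**Step 8 (key step).** The epoxide migration is an equilibrium and may stop short of completion. On long exposure to base, material may also drain away by proton shift of the γ-hydroxy enoate to a keto ester, or by transannular attack if the silyl group moves to O5. Fallback, from 9 to 11: treat 9 with NaH (1.1 equiv) in THF and intercept the equilibrating alkoxides by slow addition of Ac2O at low temperature. The allylic O1 alkoxide is the less hindered of the two and should acylate faster (Curtin–Hammett control), giving methyl 1β-acetoxy-6β-allyl-4α-(tert-butyldimethylsilyloxy)-5α,6α-epoxycyclohex-2-ene-3-carboxylate F1. The i-Bu2AlH treatment of step 9 then removes the acetate together with the ester and delivers 11.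

**Step 1.** The enzyme may not discriminate iodine from bromine completely, so that the minor binding mode, with bromine directing, erodes the enantiomeric purity. Fallback, from 2 back to 2: classical resolution. Scalemic 2 is esterified with (S)-2-methoxy-2-phenylacetic acid (DCC, DMAP, CH2Cl2, 0 °C) to the bis[(S)-2-methoxy-2-phenylacetate] of the (1S,2R)-diol F2 and the bis[(S)-2-methoxy-2-phenylacetate] of the (1R,2S)-diol F3. These diastereomers are separated by crystallisation or chromatography, and F2 is methanolysed (K2CO3, MeOH, 0 °C) to return enantiopure 2.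

**Step 5.** The peracid may also attack the terminal allyl alkene, or attack the α face, because conjugation to the ester and the allylic silyloxy group lower the reactivity of C1=C6. Fallback, from 6 to 7: a Jacobsen–Katsuki epoxidation with a chloro(salen)manganese complex, chloro[N,N′-bis(3,5-di-tert-butylsalicylidene)-1,2-cyclohexanediaminato]manganese, using NaOCl and 4-phenylpyridine N-oxide in CH2Cl2 at 0 °C. The stepwise metal-oxo mechanism prefers conjugated alkenes over isolated terminal ones, and the catalyst enantiomer that reinforces β attack is chosen. No new compound arises (F0).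

**Step 15.** Transmetalation at the crowded, fully substituted α-carbon may be slow, leaving room for protodestannylation or homocoupling of 18. Fallback, from 16 to 19: Suzuki–Miyaura coupling with commercial (E)-hept-1-enylboronic acid using Pd(PPh3)4 and Ag2O in THF/H2O at rt, which changes the transmetalating element and avoids soluble strong base. No new compound arises (F0).

**Step 16.** Opening of the oxirane or isomerisation of the dienone in acid may compete with the slow cleavage of the secondary silyl ether. Fallback, from 13 to 20: avoid protic acid.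
- Cross-metathesis of 13 with methyl methacrylate under the conditions of step 12 gives methyl (E)-4-[4α-(tert-butyldimethylsilyloxy)-3-[(tert-butyldimethylsilyloxy)methyl]-5α,6α-epoxy-1-oxocyclohex-2-en-6β-yl]-2-methylbut-2-enoate F4.
- Iodination as in step 13 gives the 2-iodo methyl ester F5.
- Stille coupling with 18 as in step 15 gives the 2-[(E)-hept-1-enyl] methyl ester F6.
- Neutral ester cleavage with Me3SnOH (1,2-dichloroethane, 70 °C) gives the bis-silylated carboxylic acid F7.
- HF·pyridine buffered with pyridine in THF at 0 °C removes both silyl ethers to give 20.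

## Further compounds

F1 | step 8 | methyl 1β-acetoxy-6β-allyl-4α-(tert-butyldimethylsilyloxy)-5α,6α-epoxycyclohex-2-ene-3-carboxylate | C1=C(C(=O)OC)[C@@H](O[Si](C)(C)C(C)(C)C)[C@H]2O[C@@]2(CC=C)[C@@H]1OC(C)=O
F2 | step 1 | bis[(S)-2-methoxy-2-phenylacetate] of (1S,2R)-3-bromo-6-iodocyclohexa-3,5-diene-1,2-diol | IC1=CC=C(Br)[C@H](OC(=O)[C@@H](OC)c2ccccc2)[C@@H]1OC(=O)[C@@H](OC)c3ccccc3
F3 | step 1 | bis[(S)-2-methoxy-2-phenylacetate] of (1R,2S)-3-bromo-6-iodocyclohexa-3,5-diene-1,2-diol | IC1=CC=C(Br)[C@@H](OC(=O)[C@@H](OC)c2ccccc2)[C@H]1OC(=O)[C@@H](OC)c3ccccc3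
F0 | step 5 | none | none
F0 | step 15 | none | none
F4 | step 16 | methyl (E)-4-[4α-(tert-butyldimethylsilyloxy)-3-[(tert-butyldimethylsilyloxy)methyl]-5α,6α-epoxy-1-oxocyclohex-2-en-6β-yl]-2-methylbut-2-enoate | C1=C(CO[Si](C)(C)C(C)(C)C)[C@@H](O[Si](C)(C)C(C)(C)C)[C@H]2O[C@@]2(C/C=C(\C)C(=O)OC)C1=O
F5 | step 16 | 2-iodo derivative of F4 | IC1=C(CO[Si](C)(C)C(C)(C)C)[C@@H](O[Si](C)(C)C(C)(C)C)[C@H]2O[C@@]2(C/C=C(\C)C(=O)OC)C1=O
F6 | step 16 | methyl (E)-4-[4α-(tert-butyldimethylsilyloxy)-3-[(tert-butyldimethylsilyloxy)methyl]-5α,6α-epoxy-2-[(E)-hept-1-en-1-yl]-1-oxocyclohex-2-en-6β-yl]-2-methylbut-2-enoate | CCCCC/C=C/C1=C(CO[Si](C)(C)C(C)(C)C)[C@@H](O[Si](C)(C)C(C)(C)C)[C@H]2O[C@@]2(C/C=C(\C)C(=O)OC)C1=O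
F7 | step 16 | (E)-4-[4α-(tert-butyldimethylsilyloxy)-3-[(tert-butyldimethylsilyloxy)methyl]-5α,6α-epoxy-2-[(E)-hept-1-en-1-yl]-1-oxocyclohex-2-en-6β-yl]-2-methylbut-2-enoic acid | CCCCC/C=C/C1=C(CO[Si](C)(C)C(C)(C)C)[C@@H](O[Si](C)(C)C(C)(C)C)[C@H]2O[C@@]2(C/C=C(\C)C(=O)O)C1=O
A1 | alternative 1 | 2-[(tert-butyldiphenylsilyloxy)methyl]-5-(2,2-dimethoxyethyl)-3-[(E)-hept-1-en-1-yl]-5-(triethylsilyloxy)cyclohex-2-en-1-one | CCCCC/C=C/C1=C(CO[Si](c2ccccc2)(c2ccccc2)C(C)(C)C)C(=O)C[C@](O[Si](CC)(CC)CC)(CC(OC)OC)C1
A2 | alternative 2 | methyl (E)-4-[4α-(tert-butyldimethylsilyloxy)-3-[(tert-butyldimethylsilyloxy)methyl]-5α,6α-epoxy-1β-hydroxy-2-vinylcyclohex-2-en-6β-yl]-2-methylbut-2-enoate | C=CC1=C(CO[Si](C)(C)C(C)(C)C)[C@@H](O[Si](C)(C)C(C)(C)C)[C@H]2O[C@@]2(C/C=C(\C)C(=O)OC)[C@@H]1O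
A3 | alternative 3 | methyl (E)-4-[4-[(tert-butyldimethylsilyloxy)methyl]-3-[(E)-hept-1-en-1-yl]-2-hydroxy-5-methoxyphenyl]-2-methylbut-2-enoate | Oc1c(/C=C/CCCCC)c(CO[Si](C)(C)C(C)(C)C)c(OC)cc1C/C=C(\C)C(=O)OC
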